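In a one-step world the solid reagent dissolves to partner, partner meets substrate, and each partner gives one target, so the product stops growing when the solid reagent, your limiting reagent, has stopped feeding it. You have this flask to forecast, with elm and cedar as earlier runs:

| setting | elm | cedar | flask |
|---|---|---|---|
| substrate | 0.40 M | 0.40 M | 0.40 M |
| other conformer | 0.14 M | 0.22 M | 0.100 M |
| solid reagent | 0.20 M | 0.20 M | 0.200 M |
| remark | run made earlier | run made earlier |  |
| time |  |  | 8.0 h |

| run | time / h | isomer of the product / % | target / % |
|---|---|---|---|
| elm | 0.500 | 14.6 | 22.8 |
| elm | 1.50 | 14.6 | 23.3 |
| elm | 3.00 | 14.1 | 22.5 |
| elm | 5.00 | 15.1 | 22.1 |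
| elm | 6.00 | 13.9 | 22.7 |
| cedar | 0.500 | 13.0 | 19.7 |
| cedar | 1.00 | 13.0 | 20.0 |
| cedar | 2.00 | 13.0 | 19.8 |
| cedar | 3.00 | 12.7 | 19.4 |
| cedar | 6.00 | 12.5 | 19.9 |

(readings scatter by 0.3 percentage points)

- solid reagent is a solid; its amount is given per volume of the solution
- candidate steps: solid reagent <-> partner; partner + other conformer -> isomer of the product; substrate + partner -> target; substrate <-> other conformer
- at the start none of the solid reagent is in solution

- share of isomer of the product in isomer of the product plus target at 1.0 min
- share of isomer of the product in isomer of the product plus target at 20 min
- share of isomer of the product in isomer of the product plus target at 8.0 h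
- which of isomer of the product and target there is more of at 8.0 h

That picture holds for the sum of the products. The first elm reading gives 37.4% of the charge, and the solid reagent over substrate and other conformer charged in elm gives 37.0%. In this flask the same limit is 40.0%. But a one-step world makes no isomer of the product, and the readings show plenty.

So add the second step, partner taking other conformer to the isomer, with the two pools kept apart. The odds of isomer to target then start by following the charged ratio of other conformer to substrate, which goes from 0.350 in elm to 0.550 in cedar. The read odds go from 0.638 to 0.650.

So add the third process, substrate and other conformer turning into each other. If that outruns the supply of partner, the charge is forgotten (Curtin–Hammett behaviour), and one number carries over: the Curtin–Hammett share, isomer in isomer plus target, pooled over both runs, 39.1%.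

This flask is charged at a ratio of 0.250, below both runs. I take that share at 20 min and 8.0 h, which makes 15.7% isomer and 24.3% target. The earliest reading is at 0.500 h, so the same figure at 1.0 min is a guess.

The forecast says 37%, 38.5% and 38.8% with target ahead, lower than mine at 1.0 min, on the ground that the “earliest product could deviate because conformers may not yet have equilibrated”.

The flask gives 38.8%, 38.4% and 38.4%, with target ahead at 24.6% against 15.4% of isomer.

    solid reagent ⇌ partner, rate k1*(cs1 - [partner]) while solid is left; crystals form when [partner] > cs1 (solubility = 0.250 M, k = 0.00447 s⁻¹)
    partner + other conformer → isomer of the product (k = 0.0384 M⁻¹ s⁻¹)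
    substrate + partner → target (k = 0.0152 M⁻¹ s⁻¹)
    substrate ⇌ other conformer (K = 0.254, k = 0.00870 s⁻¹)

Your share times the limit gave 15.7% of isomer in this flask, against the 15.4% it holds. Try it on the neighbour charged with 0.16 M of substrate and otherwise the same, at a ratio of 0.625: the limit is 76.9%, so the share gives 30.1% of isomer, and that neighbour holds 29.7%. The main reason for the low share in this flask is the backward run from other conformer to substrate: take that run away and the lead passes to the isomer, its share at 8.0 h rising from 38.4% to 87.9%.

(Readings and results stem from a simulated flask with made-up constants; the scatter is artificial.)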